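**Remarks on the chemistry (assumptions)**

- The biaryl axis has only hydroxyl and hydrogen in its ortho positions, so it is treated as freely rotating and no axial configuration is controlled.
- The stereodescriptors of the lactone partner, the key-step product and the target agree centre by centre. The (2S,3S) lactone delivers C2 (S) and the side-chain carbinol (R) of each half of the target, and the target lactone is cis (carbinol R, methyl carbon S).
- The lactone partner carries its tertiary hydroxyl as a triethylsilyl ether. This group migrates less readily to the neighbouring alkoxide freed on ring opening than a trimethylsilyl group and is still removed by fluoride. The tandem is run as a staged one-flask sequence with an acid quench before desilylation, so that no carbanion is present when the tertiary alkoxide is released.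
- Hydroxycitric acid lactone (garcinia acid) is taken as commercially available.

## Structural features

The target is an unsymmetrical dimer of two 5-hydroxychroman-4-ones joined by a C6–C6' biaryl bond ortho to both phenols. Each C2 is a quaternary stereocentre carrying a methyl ester, O1, C3 and a side-chain carbon. In one half the side chain is a cis-β-methyl-γ-butyrolactone bound through its oxygen-bearing carbon, and in the other it is the same chain opened to a 4-hydroxy-3-methylbutanoic acid. Each half has three contiguous stereocentres, C2 (S), the carbinol carbon (R) and the methyl-bearing carbon (S), six in all. Fragile points are the C2–O1 bond β to the C4 ketone (a C3 enolate can expel the aryloxide and scramble C2), the methyl esters, and the γ-hydroxy acid, which recloses to the lactone in acid. The real difficulty is the quaternary C2 next to a secondary carbinol, needed twice in the same absolute sense, and the final differentiation of two otherwise identical halves. The key step uses the fact that C4–C3–C2(O1)(CO2Me)–CH(O)–C is the skeleton and configuration of (2S,3S)-hydroxycitric acid γ-lactone, in which the lactone carbonyl becomes C4, the tertiary hydroxyl becomes O1 and the lactone ring oxygen becomes the carbinol oxygen. On the arene side, C4a sits between C5–O and C8a–O, which matches the carbon between methoxyl and fluorine of a 4,4'-difluoro-2,2'-dimethoxybiphenyl, the most acidic position of that arene, whose neighbouring fluorine serves as the leaving group for O1–C8a.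

## Logic of the disconnections

**15 to 14.** The acyl–oxygen bond of the second lactone is re-formed in the retrosynthetic sense, so the hydroxy acid half becomes a lactone. This makes the two halves identical and lets everything earlier be done twice on one molecule. The forward step must open only one of two equivalent lactones and spare two methyl esters and both C2–O1 bonds.

**14 to 13.** The two phenolic O–H bonds are replaced by O–CH3 bonds. The phenols must be masked through the organolithium, amide-base and triflation steps, and a methyl ether peri to the C4 carbonyl is the one ether a boron Lewis acid removes selectively. The forward step must leave lactones and esters alone.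

**13 to 12.** The two C–H bonds on lactone C3 and C4 of each half are removed to give butenolides. This deletes both methyl-bearing stereocentres and leaves them to a face-selective hydrogenation. The forward step must deliver hydrogen from the face away from the chromanyl group on the adjacent carbon.

**12 to 11 to 10.** The bond from the ring carbon to the methyl group is cut, and the triflate is traced back to the enol of a tetronic acid. The methyl-bearing carbon thereby becomes a carboxyl-level carbon. The forward steps need sulfonylation of the vinylogous acid only, and methyl transfer without attack on ketone or ester.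

**10 to 9 to 8.** The C3–C4 bond of each five-membered ring is cut (Dieckmann) and then the O–acetyl bond. Each side chain shrinks to CH(OH)CO2Me. The forward condensation must run through the acetate enolate faster than the chromanone C3 enolate can do damage.

**8 to 2 and 5, through 6 and 7.** In both halves the O1–C8a and C4–C4a bonds are cut. Three components result, and all four stereocentres of 8 are already present in two molecules of 5. The forward step needs attack of the aryl carbanion at the lactone carbonyl only, a single addition, and closure by the tertiary oxygen rather than the secondary one.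

**5 to 4 to 3, and 2 to 1.** The O–Si bond and the two ester O–CH3 bonds lead from 5 through 4 back to 3. The biaryl bond of 2 leads back to two molecules of 1. Both branches are simple and only ask that the lactone ring and the C–F bonds survive.

## Other disconnections considered

Alternative 1: The cut is the C2–C3 bond of each half, an aldol disconnection. In the forward direction A1, the bis(silyl enol ether) in which each ring of 2 carries a 1-silyloxyvinyl group at C3, would add at both ends to the ketone carbonyl of two molecules of the lactone α-keto ester A2. The catalyst would be Cu(OTf)2 with a bis(oxazoline) ligand, the divalent copper binding each keto ester as a chelate, and the product would be the bis(β-hydroxy ketone) A3.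
- In its favour: A2 already holds the finished cis-methyl lactone, so A3 needs only the fluoride displacement to reach 13. The five side-chain operations of the chosen plan disappear, and the chromanone is never exposed to a strong amide base. On these points it is better than the chosen plan.
- Against it: C2 must be created rather than inherited. The keto ester is far bulkier than the simple α-keto esters for which this catalysis is best established, and its neighbouring stereocentre and lactone oxygen can compete for copper. A matched or mismatched pairing must therefore be expected, and it would have to hold twice on one molecule. A2 has an epimerisable oxygen-bearing centre next to a 1,2-dicarbonyl and needs a multistep synthesis of its own.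
- Comparison: on the arene and the later SNAr closure the two plans are equal. On certainty of configuration at C2 the chosen plan is better, because it transfers the centre from the pool. On total step count Alternative 1 is at best equal, since what it saves after the coupling it spends on A2.

Alternative 2: The cut is the bond between the lactone carbonyl carbon and its CH2 neighbour, so that this carbonyl carbon comes from carbon monoxide. In the forward direction the bis(2-methylallyl) phosphinobenzoate A4 would be hydroformylated at both terminal alkene carbons with Rh(CO)2(acac) under CO and H2. The ester-bound phosphine would deliver rhodium to one alkene face and give the bis-aldehyde A5 with oxygen and methyl syn. That relationship corresponds to the cis lactone of the target.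
- In its favour: the methyl centre is set by a directing group on the existing carbinol, a control element that is the equal of, and arguably more predictable than, face shielding in a hydrogenation. No strong base is used, which is better than the chosen plan. The open-chain oxidation pattern appears directly, which suits the half of the target that is a hydroxy acid.
- Against it: A4 needs an isopropenyl group where hydroxycitric acid provides an ester. Converting one ester of three carbonyl groups in each half into that alkene has no evident selective solution, so the chiral-pool mapping would be lost or lengthened. After A5, two aldehydes must be oxidised and two hindered aryl esters cleaved beside methyl esters. The phosphine is air-sensitive.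
- Comparison: one catalytic step would replace four of the chosen plan, but three to five are added around it, so step economy is no better. On the final differentiation of the halves the two plans are equal, since both must treat one of two identical side chains differently.

Alternative 3: The cut removes both benzene rings, at C7–C8 and C4a–C5 of each, and the biaryl bond is the central bond of a succinate. In the forward direction two molecules of the chiral 6-methyldihydropyranone A6, as extended enolates or silyl dienol ethers, would react with the bis(aminomethylene)succinate A7. Each methyl carbon would displace an amino group of A7, each enone α-carbon would be acylated by an ester, and both rings would aromatise to the bis-phenol A8.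
- In its favour: A8 is the same compound as 14, so no biaryl coupling, no SNAr and no phenol protection are needed, and one step remains to the target. On convergence and protecting-group economy it is better than the chosen plan.
- Against it: A6 carries the same C2–O bond β to a ketone, but in a non-aromatic vinylogous ester. The base needed for the extended enolate would prefer the C3 protons kinetically, and a C3 enolate can expel the ring oxygen as a stabilised enolate, which would cost the C2 configuration. The twofold addition–elimination, acylation and aromatisation next to a forming hindered biaryl has no close precedent. A6 needs its own asymmetric synthesis, for example a hetero-Diels–Alder reaction on A2.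
- Comparison: on the final mono-opening the two plans are equal. On mechanism the chosen plan rests on two well-known reaction types where this one rests on an untested cascade. On step count after the coupling Alternative 3 is better; before it, it is probably worse.

Key step: step 4

## Route

Step 1
Reactants: 1 1-bromo-4-fluoro-2-methoxybenzene (2 equiv)
Product: 2 4,4'-difluoro-2,2'-dimethoxy-1,1'-biphenyl
Conditions: NiCl2(PPh3)2 (10 mol %), PPh3, Zn, Et4NI, THF, 50 °C
Reagents that add atoms: none
Why: Nickel-catalysed reductive homocoupling that joins two molecules of 1 at their bromine-bearing carbons, with zinc as the terminal reductant; zerovalent nickel inserts into C–Br and not C–F, and one ortho methoxyl is tolerated.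

Step 2
Reactants: 3 (2S,3S)-3-hydroxy-5-oxotetrahydrofuran-2,3-dicarboxylic acid (hydroxycitric acid lactone)
Product: 4 dimethyl (2S,3S)-3-hydroxy-5-oxotetrahydrofuran-2,3-dicarboxylate
Conditions: Me3SiCHN2, MeOH/PhMe, 0 °C → rt
Reagents that add atoms: trimethylsilyldiazomethane, C[Si](C)(C)C=[N+]=[N-]
Why: O-Methylation of both carboxylic acids by diazomethane released in the flask; the neutral conditions should leave the lactone closed and the tertiary hydroxyl free, and no stereocentre is touched.

Step 3
Reactants: 4 dimethyl (2S,3S)-3-hydroxy-5-oxotetrahydrofuran-2,3-dicarboxylate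
Product: 5 dimethyl (2S,3S)-5-oxo-3-(triethylsilyloxy)tetrahydrofuran-2,3-dicarboxylate
Conditions: Et3SiOTf, 2,6-lutidine, CH2Cl2, −40 → 0 °C
Reagents that add atoms: triethylsilyl trifluoromethanesulfonate, CC[Si](CC)(CC)OS(=O)(=O)C(F)(F)F
Why: Silylation of a hindered tertiary alcohol with a silyl triflate and a hindered pyridine base; the base is too weak to enolise the lactone, so β-elimination should not compete.

Step 4
Reactants: 2 4,4'-difluoro-2,2'-dimethoxy-1,1'-biphenyl; 5 dimethyl (2S,3S)-5-oxo-3-(triethylsilyloxy)tetrahydrofuran-2,3-dicarboxylate (2.6 equiv)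
Product: 8 dimethyl (2S,2'S)-2,2'-bis[(1S)-1-hydroxy-2-methoxy-2-oxoethyl]-5,5'-dimethoxy-4,4'-dioxo-[6,6'-bichromane]-2,2'-dicarboxylate, via dilithiobiaryl 6 (not isolated), via bis(aryl ketone) silyl ether 7 (not isolated)
Conditions: sBuLi (2.2 equiv), TMEDA, THF, −78 °C; 5 in THF, −78 °C; AcOH (1 equiv per Li), −78 °C; then Bu4NF (excess), THF, −20 °C → rt
Reagents that add atoms: none
Why: sBuLi/TMEDA removes the proton between fluorine and methoxyl on each ring of 2 (directed ortho metalation at the most acidic C–H), and 6 is held at −78 °C, where loss of LiF to an aryne is not yet significant. Each C–Li bond adds to the lactone carbonyl of 5 (C4–C4a), the only acyl carbon beside an unbranched CH2, and the five-membered lithium lactolate does not collapse at −78 °C, so no ketone is offered for a second addition; the closest known case is the addition of aryllithiums to persilylated sugar lactones. AcOH removes all carbanion before warming and leaves 7, a γ-hydroxy ketone in equilibrium with its lactol. Bu4NF then cleaves the two triethylsilyl ethers, and each tertiary alkoxide attacks the fluorine-bearing carbon ortho to the new ketone, forms a Meisenheimer adduct stabilised by that ketone and expels fluoride (O1–C8a); the closest known reaction type is the intramolecular SNAr of β-hydroxy ortho-fluoroaryl ketones to chroman-4-ones. Each pyranone ring closes by a six-membered addition–elimination, formally 6-endo-trig because the C4a–C8a bond that relays the charge to the ketone lies inside the new ring, whereas closure by the secondary hydroxyl would need a seven-membered ring. No stereocentre is formed: C2 and the carbinol carbon of each half are C3 and C2 of 5, and no bond to either is broken. The step needs lactone-over-ester selectivity, which the quaternary and tertiary carbons beside the two esters and the two ortho substituents of the nucleophile should provide, and closure faster than retro-aldol cleavage, which is held back because it would have to release an α-keto ester and is therefore uphill and reversible.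

Step 5
Reactants: 8 dimethyl (2S,2'S)-2,2'-bis[(1S)-1-hydroxy-2-methoxy-2-oxoethyl]-5,5'-dimethoxy-4,4'-dioxo-[6,6'-bichromane]-2,2'-dicarboxylate
Product: 9 dimethyl (2S,2'S)-2,2'-bis[(1S)-1-acetoxy-2-methoxy-2-oxoethyl]-5,5'-dimethoxy-4,4'-dioxo-[6,6'-bichromane]-2,2'-dicarboxylate
Conditions: Ac2O, pyridine, DMAP (cat.), CH2Cl2, 0 °C → rt
Reagents that add atoms: acetic anhydride, CC(=O)OC(C)=O
Why: DMAP-catalysed acylation of the only free hydroxyl in each half; the conditions are too weakly basic to enolise the chromanone.

Step 6
Reactants: 9 dimethyl (2S,2'S)-2,2'-bis[(1S)-1-acetoxy-2-methoxy-2-oxoethyl]-5,5'-dimethoxy-4,4'-dioxo-[6,6'-bichromane]-2,2'-dicarboxylate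
Product: 10 dimethyl (2S,2'S)-2,2'-bis[(2R)-3-hydroxy-5-oxo-2,5-dihydrofuran-2-yl]-5,5'-dimethoxy-4,4'-dioxo-[6,6'-bichromane]-2,2'-dicarboxylate
Conditions: LiN(SiMe3)2 (6 equiv), THF, −78 → −30 °C; 1 M HCl
Reagents that add atoms: none
Why: Dieckmann condensation in its tetronic acid form: each acetate enolate attacks the methyl ester on the same carbinol carbon in a 5-exo-trig acyl substitution and expels methoxide, giving the tetronic acid. Attack on the C2 ester would need a six-membered spiro closure at a neopentyl carbonyl, and the chromanone enolates formed by the excess base are kept cold; the carbinol C–H is not removed, so its configuration is retained.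

Step 7
Reactants: 10 dimethyl (2S,2'S)-2,2'-bis[(2R)-3-hydroxy-5-oxo-2,5-dihydrofuran-2-yl]-5,5'-dimethoxy-4,4'-dioxo-[6,6'-bichromane]-2,2'-dicarboxylate
Product: 11 dimethyl (2S,2'S)-5,5'-dimethoxy-4,4'-dioxo-2,2'-bis[(2S)-5-oxo-3-(trifluoromethylsulfonyloxy)-2,5-dihydrofuran-2-yl]-[6,6'-bichromane]-2,2'-dicarboxylate (same spatial arrangement as in 10; only the descriptor of the furanone carbon changes)
Conditions: Tf2O, iPr2NEt, CH2Cl2, −78 °C
Reagents that add atoms: trifluoromethanesulfonic anhydride, O=S(=O)(OS(=O)(=O)C(F)(F)F)C(F)(F)F
Why: O-Sulfonylation of a vinylogous carboxylic acid as its ammonium salt, which should be far faster than enol triflation of the aryl ketone at −78 °C.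

Step 8
Reactants: 11 dimethyl (2S,2'S)-5,5'-dimethoxy-4,4'-dioxo-2,2'-bis[(2S)-5-oxo-3-(trifluoromethylsulfonyloxy)-2,5-dihydrofuran-2-yl]-[6,6'-bichromane]-2,2'-dicarboxylate
Product: 12 dimethyl (2S,2'S)-5,5'-dimethoxy-2,2'-bis[(2R)-3-methyl-5-oxo-2,5-dihydrofuran-2-yl]-4,4'-dioxo-[6,6'-bichromane]-2,2'-dicarboxylate
Conditions: Me2CuLi (from MeLi and CuI), THF, −78 °C; NH4Cl (aq)
Reagents that add atoms: lithium dimethylcuprate, [Li+].C[Cu-]C
Why: Coupling of a β-sulfonyloxy enoate with Me2CuLi by conjugate addition and loss of triflate; at −78 °C the cuprate should not add to the aryl ketone or the esters and is too weakly basic to remove the γ-proton of the butenolide.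

Step 9
Reactants: 12 dimethyl (2S,2'S)-5,5'-dimethoxy-2,2'-bis[(2R)-3-methyl-5-oxo-2,5-dihydrofuran-2-yl]-4,4'-dioxo-[6,6'-bichromane]-2,2'-dicarboxylate
Product: 13 dimethyl (2S,2'S)-5,5'-dimethoxy-2,2'-bis[(2R,3S)-3-methyl-5-oxotetrahydrofuran-2-yl]-4,4'-dioxo-[6,6'-bichromane]-2,2'-dicarboxylate
Conditions: H2 (5 bar), Pd/C, EtOAc, rt
Reagents that add atoms: none
Why: Heterogeneous syn hydrogenation of a butenolide; the surface binds the alkene face opposite to the bulky chromanyl group on the adjacent sp3 carbon, so both hydrogens arrive from that face and the methyl group ends cis to the chromanyl group (3S), as in the known cis-selective hydrogenation of 4-methyl-5-alkylbutenolides.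

Step 10
Reactants: 13 dimethyl (2S,2'S)-5,5'-dimethoxy-2,2'-bis[(2R,3S)-3-methyl-5-oxotetrahydrofuran-2-yl]-4,4'-dioxo-[6,6'-bichromane]-2,2'-dicarboxylate
Product: 14 dimethyl (2S,2'S)-5,5'-dihydroxy-2,2'-bis[(2R,3S)-3-methyl-5-oxotetrahydrofuran-2-yl]-4,4'-dioxo-[6,6'-bichromane]-2,2'-dicarboxylate
Conditions: BCl3, CH2Cl2, −78 → 0 °C; H2O
Reagents that add atoms: none
Why: Chelation-assisted demethylation: boron binds between the C4 carbonyl and the peri methoxyl oxygen and chloride attacks the methyl group; methyl esters and lactones should not react at this temperature.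

Step 11
Reactants: 14 dimethyl (2S,2'S)-5,5'-dihydroxy-2,2'-bis[(2R,3S)-3-methyl-5-oxotetrahydrofuran-2-yl]-4,4'-dioxo-[6,6'-bichromane]-2,2'-dicarboxylate
Product: 15 (3S,4R)-4-hydroxy-4-[(2S)-5-hydroxy-6-{(2S)-5-hydroxy-2-(methoxycarbonyl)-2-[(2R,3S)-3-methyl-5-oxotetrahydrofuran-2-yl]-4-oxochroman-6-yl}-2-(methoxycarbonyl)-4-oxochroman-2-yl]-3-methylbutanoic acid
Conditions: LiOH (3.0 equiv), THF/H2O, 0 °C; HCl to pH 4, 0 °C
Reagents that add atoms: lithium hydroxide, [Li+].[OH-]
Why: Saponification of a γ-lactone by acyl–oxygen cleavage: two equivalents of hydroxide are held by the phenols, and the third should open a strained, unhindered lactone faster than the tertiary methyl esters; cold, mild acidification should protonate the carboxylate without re-closing the ring, and unreacted 14 is returned to the step.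

## Compound list

1 | 1-bromo-4-fluoro-2-methoxybenzene | COc1cc(F)ccc1Br | starting material
2 | 4,4'-difluoro-2,2'-dimethoxy-1,1'-biphenyl | COc1cc(F)ccc1-c1ccc(F)cc1OC | intermediate
3 | (2S,3S)-3-hydroxy-5-oxotetrahydrofuran-2,3-dicarboxylic acid | OC(=O)[C@]1(O)CC(=O)O[C@@H]1C(=O)O | starting material
4 | dimethyl (2S,3S)-3-hydroxy-5-oxotetrahydrofuran-2,3-dicarboxylate | COC(=O)[C@]1(O)CC(=O)O[C@@H]1C(=O)OC | intermediate
5 | dimethyl (2S,3S)-5-oxo-3-(triethylsilyloxy)tetrahydrofuran-2,3-dicarboxylate | COC(=O)[C@]1(O[Si](CC)(CC)CC)CC(=O)O[C@@H]1C(=O)OC | intermediate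
6 | 4,4'-difluoro-3,3'-dilithio-2,2'-dimethoxybiphenyl | COc1c([Li])c(F)ccc1-c1ccc(F)c([Li])c1OC | intermediate
7 | 4,4'-difluoro-3,3'-bis[(3S,4S)-4-hydroxy-3,4-bis(methoxycarbonyl)-3-(triethylsilyloxy)butanoyl]-2,2'-dimethoxybiphenyl (open form of the bis-lactol) | COC(=O)[C@](O[Si](CC)(CC)CC)(CC(=O)c1c(F)ccc(-c2ccc(F)c(C(=O)C[C@@](O[Si](CC)(CC)CC)(C(=O)OC)[C@H](O)C(=O)OC)c2OC)c1OC)[C@H](O)C(=O)OC | intermediate
8 | dimethyl (2S,2'S)-2,2'-bis[(1S)-1-hydroxy-2-methoxy-2-oxoethyl]-5,5'-dimethoxy-4,4'-dioxo-[6,6'-bichromane]-2,2'-dicarboxylate | COC(=O)[C@@]1([C@H](O)C(=O)OC)CC(=O)c2c(ccc(-c3ccc4c(c3OC)C(=O)C[C@@](C(=O)OC)([C@H](O)C(=O)OC)O4)c2OC)O1 | intermediate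
9 | dimethyl (2S,2'S)-2,2'-bis[(1S)-1-acetoxy-2-methoxy-2-oxoethyl]-5,5'-dimethoxy-4,4'-dioxo-[6,6'-bichromane]-2,2'-dicarboxylate | COC(=O)[C@@]1([C@H](OC(C)=O)C(=O)OC)CC(=O)c2c(ccc(-c3ccc4c(c3OC)C(=O)C[C@@](C(=O)OC)([C@H](OC(C)=O)C(=O)OC)O4)c2OC)O1 | intermediate
10 | dimethyl (2S,2'S)-2,2'-bis[(2R)-3-hydroxy-5-oxo-2,5-dihydrofuran-2-yl]-5,5'-dimethoxy-4,4'-dioxo-[6,6'-bichromane]-2,2'-dicarboxylate | COC(=O)[C@@]1([C@@H]5OC(=O)C=C5O)CC(=O)c2c(ccc(-c3ccc4c(c3OC)C(=O)C[C@@](C(=O)OC)([C@@H]6OC(=O)C=C6O)O4)c2OC)O1 | intermediate
11 | dimethyl (2S,2'S)-5,5'-dimethoxy-4,4'-dioxo-2,2'-bis[(2S)-5-oxo-3-(trifluoromethylsulfonyloxy)-2,5-dihydrofuran-2-yl]-[6,6'-bichromane]-2,2'-dicarboxylate | COC(=O)[C@@]1([C@@H]5OC(=O)C=C5OS(=O)(=O)C(F)(F)F)CC(=O)c2c(ccc(-c3ccc4c(c3OC)C(=O)C[C@@](C(=O)OC)([C@@H]6OC(=O)C=C6OS(=O)(=O)C(F)(F)F)O4)c2OC)O1 | intermediate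
12 | dimethyl (2S,2'S)-5,5'-dimethoxy-2,2'-bis[(2R)-3-methyl-5-oxo-2,5-dihydrofuran-2-yl]-4,4'-dioxo-[6,6'-bichromane]-2,2'-dicarboxylate | COC(=O)[C@@]1([C@@H]5OC(=O)C=C5C)CC(=O)c2c(ccc(-c3ccc4c(c3OC)C(=O)C[C@@](C(=O)OC)([C@@H]6OC(=O)C=C6C)O4)c2OC)O1 | intermediate
13 | dimethyl (2S,2'S)-5,5'-dimethoxy-2,2'-bis[(2R,3S)-3-methyl-5-oxotetrahydrofuran-2-yl]-4,4'-dioxo-[6,6'-bichromane]-2,2'-dicarboxylate | COC(=O)[C@@]1([C@@H]5OC(=O)C[C@@H]5C)CC(=O)c2c(ccc(-c3ccc4c(c3OC)C(=O)C[C@@](C(=O)OC)([C@@H]6OC(=O)C[C@@H]6C)O4)c2OC)O1 | intermediate
14 | dimethyl (2S,2'S)-5,5'-dihydroxy-2,2'-bis[(2R,3S)-3-methyl-5-oxotetrahydrofuran-2-yl]-4,4'-dioxo-[6,6'-bichromane]-2,2'-dicarboxylate | COC(=O)[C@@]1([C@@H]5OC(=O)C[C@@H]5C)CC(=O)c2c(ccc(-c3ccc4c(c3O)C(=O)C[C@@](C(=O)OC)([C@@H]6OC(=O)C[C@@H]6C)O4)c2O)O1 | intermediate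
15 | (3S,4R)-4-hydroxy-4-[(2S)-5-hydroxy-6-{(2S)-5-hydroxy-2-(methoxycarbonyl)-2-[(2R,3S)-3-methyl-5-oxotetrahydrofuran-2-yl]-4-oxochroman-6-yl}-2-(methoxycarbonyl)-4-oxochroman-2-yl]-3-methylbutanoic acid | COC(=O)[C@@]1([C@H](O)[C@@H](C)CC(=O)O)CC(=O)c2c(ccc(-c3ccc4c(c3O)C(=O)C[C@@](C(=O)OC)([C@@H]3OC(=O)C[C@@H]3C)O4)c2O)O1 | target

## Step count and least certain steps

Total: 11 steps. Longest linear sequence: 10 steps (3 to 15, steps 2 to 11); the arene branch joins after one step.

**Step 4 (key step).** The most likely failure is proton transfer from the lactone CH2 to the hindered aryl carbanion, followed by loss of silanolate, in competition with carbonyl addition. Because two additions must succeed on one dianion, this would leave mono-adducts. In the second stage, reversible retro-aldol and re-aldol at the tertiary alkoxide could erode the configuration at the future C2 before ring closure. The fallback builds the biaryl last. It sets out from 1 and 5: 1 is deprotonated between fluorine and methoxyl with LiN(iPr)2 in THF at −78 °C to the monolithio bromoarene 1-bromo-4-fluoro-3-lithio-2-methoxybenzene F1, which adds to 5 used in larger excess. After the same AcOH quench this gives the monomeric aryl ketone silyl ether F2, and Bu4NF closes it to the 6-bromochromanone F3. Homocoupling of two molecules of F3 with NiCl2(PPh3)2 and Zn, as in step 1, returns to the route at 8. The monoanion is soluble, each event has to succeed only once per molecule, and the closure can be optimised on a simple substrate.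

**Step 6.** The chromanone C3 protons are more acidic than the acetate protons, so the C3 enolate forms first. It could attack the acetate carbonyl (oxygen-to-carbon acyl transfer) or expel the aryloxide, which would open the pyranone ring and lose the C2 configuration on re-closure. The fallback avoids strong base. It sets out from 8, which is acylated with mono-tert-butyl malonate (DCC, DMAP) to the bis(tert-butyl malonate) F4. The malonate CH2 is acidic enough for DBU in MeCN, which should leave the chromanone untouched, and Dieckmann closure gives the bis(tert-butoxycarbonyl tetronic acid) F5. CF3CO2H then removes the tert-butyl group, and the β-keto acid loses CO2 to return to the route at 10. This costs one extra step.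

**Step 11.** Hydroxide may be consumed unselectively: the phenols take two equivalents, and the remainder opens none, one or both lactones statistically. Slow saponification of a methyl ester and re-closure of the hydroxy acid on acidification are further losses. The fallback approaches from the open side. It sets out from 14, which is treated with excess LiOH to open both lactones to the bis(hydroxy acid) F6. Buffered acid at about pH 3 (0 °C → rt), followed by chromatography, then allows one ring to re-close and reaches 15. Unchanged F6 and over-closed 14 are both recycled.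

**Step 9.** Face discrimination could be insufficient, or uptake slow, at a trisubstituted alkene beside a carbon that carries a quaternary centre. The allylic C–O bond of the butenolide could also undergo hydrogenolysis on palladium. The fallback moves stereocontrol from the substrate to the catalyst: homogeneous hydrogenation of 12 with Ru(OAc)2(BINAP) and H2 in MeOH, with the ligand enantiomer chosen to reinforce the substrate's preference. This divalent ruthenium catalyst binds the lactone carbonyl and does not cleave allylic C–O bonds. It sets out from 12 and returns at 13 without a new compound (F0).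

## Further compounds

F1 | step 4 | 1-bromo-4-fluoro-3-lithio-2-methoxybenzene | COc1c(Br)ccc(F)c1[Li]
F2 | step 4 | dimethyl (2S,3S)-2-[2-(3-bromo-6-fluoro-2-methoxyphenyl)-2-oxoethyl]-3-hydroxy-2-(triethylsilyloxy)butanedioate | COC(=O)[C@](O[Si](CC)(CC)CC)(CC(=O)c1c(F)ccc(Br)c1OC)[C@H](O)C(=O)OC
F3 | step 4 | methyl (2S)-6-bromo-2-[(1S)-1-hydroxy-2-methoxy-2-oxoethyl]-5-methoxy-4-oxochromane-2-carboxylate | COC(=O)[C@@]1([C@H](O)C(=O)OC)CC(=O)c2c(ccc(Br)c2OC)O1
F4 | step 6 | dimethyl (2S,2'S)-2,2'-bis{(1S)-1-[(3-tert-butoxy-3-oxopropanoyl)oxy]-2-methoxy-2-oxoethyl}-5,5'-dimethoxy-4,4'-dioxo-[6,6'-bichromane]-2,2'-dicarboxylate | COC(=O)[C@@]1([C@H](OC(=O)CC(=O)OC(C)(C)C)C(=O)OC)CC(=O)c2c(ccc(-c3ccc4c(c3OC)C(=O)C[C@@](C(=O)OC)([C@H](OC(=O)CC(=O)OC(C)(C)C)C(=O)OC)O4)c2OC)O1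
F5 | step 6 | dimethyl (2S,2'S)-2,2'-bis[(2R)-4-(tert-butoxycarbonyl)-3-hydroxy-5-oxo-2,5-dihydrofuran-2-yl]-5,5'-dimethoxy-4,4'-dioxo-[6,6'-bichromane]-2,2'-dicarboxylate | COC(=O)[C@@]1([C@@H]5OC(=O)C(C(=O)OC(C)(C)C)=C5O)CC(=O)c2c(ccc(-c3ccc4c(c3OC)C(=O)C[C@@](C(=O)OC)([C@@H]6OC(=O)C(C(=O)OC(C)(C)C)=C6O)O4)c2OC)O1
F6 | step 11 | (3S,4R,3'S,4'R)-4,4'-[(2S,2'S)-5,5'-dihydroxy-2,2'-bis(methoxycarbonyl)-4,4'-dioxo-[6,6'-bichromane]-2,2'-diyl]bis(4-hydroxy-3-methylbutanoic acid) | COC(=O)[C@@]1([C@H](O)[C@@H](C)CC(=O)O)CC(=O)c2c(ccc(-c3ccc4c(c3O)C(=O)C[C@@](C(=O)OC)([C@H](O)[C@@H](C)CC(=O)O)O4)c2O)O1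
F0 | step 9 | none | none
A1 | alternative 1 | 4,4'-difluoro-2,2'-dimethoxy-3,3'-bis[1-(trimethylsilyloxy)vinyl]biphenyl | C=C(O[Si](C)(C)C)c1c(F)ccc(-c2ccc(F)c(C(=C)O[Si](C)(C)C)c2OC)c1OC
A2 | alternative 1 | methyl 2-[(2R,3S)-3-methyl-5-oxotetrahydrofuran-2-yl]-2-oxoacetate | COC(=O)C(=O)[C@@H]1OC(=O)C[C@@H]1C
A3 | alternative 1 | biaryl bis(β-hydroxy ketone) with both tertiary carbinols (S) and both (2R,3S) lactones in place | COC(=O)[C@@](O)([C@@H]5OC(=O)C[C@@H]5C)CC(=O)c1c(F)ccc(-c3ccc(F)c(c3OC)C(=O)C[C@@](O)(C(=O)OC)[C@@H]3OC(=O)C[C@@H]3C)c1OC
A4 | alternative 2 | 5,5'-di-O-methyl bis-chromanone whose C2 side chains are (1R)-2-methylallyl 2-(diphenylphosphanyl)benzoates | COC(=O)[C@@]1([C@H](OC(=O)c6ccccc6P(c6ccccc6)c6ccccc6)C(C)=C)CC(=O)c2c(ccc(-c3ccc4c(c3OC)C(=O)C[C@@](C(=O)OC)([C@H](OC(=O)c3ccccc3P(c3ccccc3)c3ccccc3)C(C)=C)O4)c2OC)O1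
A5 | alternative 2 | bis-aldehyde with syn acyloxy and methyl centres in each side chain | COC(=O)[C@@]1([C@H](OC(=O)c6ccccc6P(c6ccccc6)c6ccccc6)[C@@H](C)CC=O)CC(=O)c2c(ccc(-c3ccc4c(c3OC)C(=O)C[C@@](C(=O)OC)([C@H](OC(=O)c3ccccc3P(c3ccccc3)c3ccccc3)[C@@H](C)CC=O)O4)c2OC)O1
A6 | alternative 3 | methyl (2S)-6-methyl-2-[(2R,3S)-3-methyl-5-oxotetrahydrofuran-2-yl]-4-oxo-3,4-dihydro-2H-pyran-2-carboxylate | COC(=O)[C@@]1([C@@H]2OC(=O)C[C@@H]2C)CC(=O)C=C(C)O1
A7 | alternative 3 | dimethyl (2E,3E)-2,3-bis[(dimethylamino)methylidene]butanedioate (alkene geometry is lost on aromatisation) | COC(=O)/C(=C/N(C)C)/C(=C\N(C)C)C(=O)OC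
A8 | alternative 3 | bis-chromanone bislactone with free phenols, identical with 14 | COC(=O)[C@@]1([C@@H]5OC(=O)C[C@@H]5C)CC(=O)c2c(ccc(-c3ccc4c(c3O)C(=O)C[C@@](C(=O)OC)([C@@H]3OC(=O)C[C@@H]3C)O4)c2O)O1
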